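**Plan**

- Retrosynthesis first removes the three O-protecting groups and the C3–CHO bond, then opens the furan ring at O1–C7a together with the C7–CH2(prenyl) bond. This leads back to a 3-bromo-4-alkoxy deoxybenzoin and prenyl bromide.
- The deoxybenzoin is cut at the aryl–C(=O) bond into a 5-prenylresorcinol aryl metal (C5'–prenyl bond from 4,6-dibromoresorcinol) and the Weinreb amide of 3-bromo-4-hydroxyphenylacetic acid.
- Forward: the two arenes are made separately and joined as the ketone. The furan ring, the only ring formed, closes in the aryne step, which also installs the C7 prenyl group. C3 formylation and two deprotections finish the route.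
- Enabling feature: O1 (on C7a) and the prenyl CH2 (on C7) sit on adjacent carbons of the benzo ring, directly beside O6. A heteroatom and a carbon electrophile added across a C7≡C7a aryne flanked by an alkoxy group give exactly this pattern.
- Stereochemistry: the target has no stereocentre and no stereogenic double bond. The only geometric requirement is the Z enolate in the key step.

Key step: step 6

Remark: the target is achiral, so the "single enantiomer" is the compound itself and no asymmetric step is needed.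
Remark on protecting groups: O6 carries MOM, which chelates the C7 anion. The resorcinol oxygens carry TIPS, which is bulky and non-coordinating, so the hydrogen between them is not metalated by the amide base.
Assumption: (2-bromo-4-hydroxyphenyl)acetic acid, needed only in a fallback, is taken as purchasable.
Abbreviations: prenyl = 3-methylbut-2-en-1-yl; TIPS = triisopropylsilyl; MOM = methoxymethyl; TMPH = 2,2,6,6-tetramethylpiperidine.

**Route**

Step 1
Reactants: 1 3-bromo-4-hydroxyphenylacetic acid
Product: 2 2-(3-bromo-4-hydroxyphenyl)-N-methoxy-N-methylacetamide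
Conditions: MeNHOMe·HCl, EDC·HCl, HOBt (cat.), N-methylmorpholine, CH2Cl2, 0 °C → rt
Reagents that add atoms: N,O-dimethylhydroxylamine hydrochloride, CNOC.Cl
Why: Carbodiimide amide coupling, in which the amine should outcompete the weakly nucleophilic ortho-bromophenol for the activated ester, so the Weinreb amide forms without prior phenol protection.

Step 2
Reactants: 2 2-(3-bromo-4-hydroxyphenyl)-N-methoxy-N-methylacetamide
Product: 3 2-[3-bromo-4-(methoxymethoxy)phenyl]-N-methoxy-N-methylacetamide
Conditions: MOMCl, i-Pr2NEt, CH2Cl2, 0 °C → rt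
Reagents that add atoms: chloromethyl methyl ether, COCCl
Why: O-alkylation of the phenol with MOMCl (Williamson-type acetal formation) installs the chelating ether that later holds the C7 anion.

Step 3
Reactants: 4 4,6-dibromoresorcinol
Product: 5 1,5-dibromo-2,4-bis(triisopropylsilyloxy)benzene
Conditions: TIPSCl, imidazole, DMF, rt
Reagents that add atoms: triisopropylsilyl chloride, CC(C)[Si](Cl)(C(C)C)C(C)C
Why: Imidazole-promoted silylation of both phenols gives ethers that tolerate organolithium reagents and shield the ring hydrogen between them.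

Step 4
Reactants: 5 1,5-dibromo-2,4-bis(triisopropylsilyloxy)benzene; 6 prenyl bromide (1-bromo-3-methylbut-2-ene)
Product: 9 1-bromo-5-prenyl-2,4-bis(triisopropylsilyloxy)benzene, via aryllithium 7 (not isolated), via arylcopper 8 (not isolated)
Conditions: n-BuLi (1.0 equiv), THF, −78 °C; CuBr·SMe2, −78 °C; 6, −78 → 0 °C
Reagents that add atoms: none
Why: Mono bromine–lithium exchange (a second exchange on the aryl anion is much slower), copper transmetalation and SN2 allylation at the primary carbon of prenyl bromide form the standard entry to linear aryl prenyl groups; the aryllithium is kept at −78 °C so that silicon does not migrate from oxygen to carbon.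

Step 5
Reactants: 9 1-bromo-5-prenyl-2,4-bis(triisopropylsilyloxy)benzene; 3 2-[3-bromo-4-(methoxymethoxy)phenyl]-N-methoxy-N-methylacetamide
Product: 12 2-[3-bromo-4-(methoxymethoxy)phenyl]-1-[5-prenyl-2,4-bis(triisopropylsilyloxy)phenyl]ethan-1-one, via aryllithium 10 (not isolated), via aryl Grignard reagent 11 (not isolated)
Conditions: n-BuLi, THF, −78 °C; MgBr2·OEt2, −78 → 0 °C; 3, 0 °C → rt; H2O quench, aq. NH4Cl work-up
Reagents that add atoms: none
Why: Weinreb ketone synthesis, in which the less basic aryl Grignard reagent should add to the amide rather than enolise it or exchange with its aryl bromide, and the chelated tetrahedral adduct releases the ketone only on work-up.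

Step 6
Reactants: 12 2-[3-bromo-4-(methoxymethoxy)phenyl]-1-[5-prenyl-2,4-bis(triisopropylsilyloxy)phenyl]ethan-1-one; 6 prenyl bromide
Product: 17 6-(methoxymethoxy)-7-prenyl-2-[5-prenyl-2,4-bis(triisopropylsilyloxy)phenyl]-1-benzofuran, via lithium enolate 13 (not isolated), via aryne enolate 14 (not isolated), via 7-lithiobenzofuran 15 (not isolated), via 7-cupriobenzofuran 16 (not isolated)
Conditions: LiTMP (2.4 equiv, from TMPH/n-BuLi), THF, −78 → −40 °C; CuBr·SMe2 (1.2 equiv), −78 °C; 6 (3 equiv), −78 → 0 °C
Reagents that add atoms: none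
Why: Proposed new method: the first equivalent of LiTMP should give the Z lithium enolate 13, the second removes the only hydrogen next to bromine (H-2 of the bromoarene, held close to the base by the enolate O–Li), and immediate loss of LiBr gives aryne 14, whose enolate oxygen lies in the aryne plane and adds to the nearer aryne carbon in a 5-exo-dig closure that forms O1–C7a and the furan ring, attack through carbon being excluded because it would need a three-membered ring. The closest known reaction type is the anionic aryne cyclisation of meta-haloanilides and of tethered amines to 7-lithiated benzoxazoles and indolines that are then quenched with electrophiles; an enolate oxygen as the tethered nucleophile has not been shown. Regiochemistry needs no external control, because the tether reaches only C7a and the inductive effect of the 6-alkoxy group likewise puts the negative charge on C7, where anion 15 sits in a MOM chelate between two oxygens and is expected to be a weaker base than LiTMP, so it should persist beside tetramethylpiperidine. Site selectivity of the metalation rests on the substrate: the TIPS ethers do not coordinate lithium and shield H-3' of the resorcinol ring, and lithiation at H-5 next to the single MOM group is at most reversible, whereas the anion next to bromine is drained irreversibly by loss of LiBr. Transmetalation to arylcopper 16 and substitution of prenyl bromide at its primary carbon should give the linear C7 prenyl group, as in the prenylation of ortho-lithiated MOM ethers; no stereocentre is formed.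

Step 7
Reactants: 17 6-(methoxymethoxy)-7-prenyl-2-[5-prenyl-2,4-bis(triisopropylsilyloxy)phenyl]-1-benzofuran
Product: 19 6-(methoxymethoxy)-7-prenyl-2-[5-prenyl-2,4-bis(triisopropylsilyloxy)phenyl]-1-benzofuran-3-carbaldehyde, via iminium chloride 18 (not isolated)
Conditions: POCl3, DMF, 0 → 40 °C; then ice-water, aq. NaOAc
Reagents that add atoms: N,N-dimethylformamide, CN(C)C=O; water, O
Why: Vilsmeier–Haack formylation at C3, the β-carbon of the furan enol ether that is further activated by the 2-aryl group and is the usual site of electrophilic substitution in 2-arylbenzofurans, followed by hydrolysis of iminium salt 18.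

Step 8
Reactants: 19 6-(methoxymethoxy)-7-prenyl-2-[5-prenyl-2,4-bis(triisopropylsilyloxy)phenyl]-1-benzofuran-3-carbaldehyde
Product: 20 6-hydroxy-7-prenyl-2-[5-prenyl-2,4-bis(triisopropylsilyloxy)phenyl]-1-benzofuran-3-carbaldehyde
Conditions: 3 M aq. HCl, MeOH–THF, rt → 40 °C
Reagents that add atoms: none
Why: Acid-catalysed acetal exchange of the aryl MOM ether with methanol, mild enough for aryl TIPS ethers, with only one phenol next to a prenyl group exposed to acid at this stage and any dimethyl acetal of the aldehyde reverting on aqueous work-up.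

Step 9
Reactants: 20 6-hydroxy-7-prenyl-2-[5-prenyl-2,4-bis(triisopropylsilyloxy)phenyl]-1-benzofuran-3-carbaldehyde
Product: 21 Eryvarin Q, 2-(2,4-dihydroxy-5-prenylphenyl)-6-hydroxy-7-prenyl-1-benzofuran-3-carbaldehyde
Conditions: TBAF, AcOH, THF, 0 °C
Reagents that add atoms: none
Why: Buffered fluoride cleavage of the two aryl silyl ethers avoids acid beside both ortho-prenyl phenols and leaves the aldehyde untouched.

**Compound list**

1 | 3-bromo-4-hydroxyphenylacetic acid | O=C(O)Cc1ccc(O)c(Br)c1 | starting material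
2 | 2-(3-bromo-4-hydroxyphenyl)-N-methoxy-N-methylacetamide | CON(C)C(=O)Cc1ccc(O)c(Br)c1 | intermediate
3 | 2-[3-bromo-4-(methoxymethoxy)phenyl]-N-methoxy-N-methylacetamide | CON(C)C(=O)Cc1ccc(OCOC)c(Br)c1 | intermediate
4 | 4,6-dibromoresorcinol | Oc1cc(O)c(Br)cc1Br | starting material
5 | 1,5-dibromo-2,4-bis(triisopropylsilyloxy)benzene | CC(C)[Si](Oc1cc(O[Si](C(C)C)(C(C)C)C(C)C)c(Br)cc1Br)(C(C)C)C(C)C | intermediate
6 | prenyl bromide (1-bromo-3-methylbut-2-ene) | CC(C)=CCBr | starting material
7 | [5-bromo-2,4-bis(triisopropylsilyloxy)phenyl]lithium | [Li]c1cc(Br)c(O[Si](C(C)C)(C(C)C)C(C)C)cc1O[Si](C(C)C)(C(C)C)C(C)C | intermediate (not isolated)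
8 | [5-bromo-2,4-bis(triisopropylsilyloxy)phenyl]copper | [Cu]c1cc(Br)c(O[Si](C(C)C)(C(C)C)C(C)C)cc1O[Si](C(C)C)(C(C)C)C(C)C | intermediate (not isolated)
9 | 1-bromo-5-prenyl-2,4-bis(triisopropylsilyloxy)benzene | CC(C)=CCc1cc(Br)c(O[Si](C(C)C)(C(C)C)C(C)C)cc1O[Si](C(C)C)(C(C)C)C(C)C | intermediate
10 | [5-prenyl-2,4-bis(triisopropylsilyloxy)phenyl]lithium | [Li]c1cc(CC=C(C)C)c(O[Si](C(C)C)(C(C)C)C(C)C)cc1O[Si](C(C)C)(C(C)C)C(C)C | intermediate (not isolated)
11 | [5-prenyl-2,4-bis(triisopropylsilyloxy)phenyl]magnesium bromide | Br[Mg]c1cc(CC=C(C)C)c(O[Si](C(C)C)(C(C)C)C(C)C)cc1O[Si](C(C)C)(C(C)C)C(C)C | intermediate (not isolated)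
12 | 2-[3-bromo-4-(methoxymethoxy)phenyl]-1-[5-prenyl-2,4-bis(triisopropylsilyloxy)phenyl]ethan-1-one | COCOc1ccc(CC(=O)c2cc(CC=C(C)C)c(O[Si](C(C)C)(C(C)C)C(C)C)cc2O[Si](C(C)C)(C(C)C)C(C)C)cc1Br | intermediate
13 | Z lithium enolate of ketone 12 | [Li]O/C(=C\c1ccc(OCOC)c(Br)c1)c1cc(CC=C(C)C)c(O[Si](C(C)C)(C(C)C)C(C)C)cc1O[Si](C(C)C)(C(C)C)C(C)C | intermediate (not isolated)
14 | Z lithium enolate carrying the 3-(methoxymethoxy)aryne (aryne between the former C–Br carbon and its CH neighbour) | [Li]O/C(=C\C1=CC=C(OCOC)C#C1)c1cc(CC=C(C)C)c(O[Si](C(C)C)(C(C)C)C(C)C)cc1O[Si](C(C)C)(C(C)C)C(C)C | intermediate (not isolated)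
15 | {6-(methoxymethoxy)-2-[5-prenyl-2,4-bis(triisopropylsilyloxy)phenyl]-1-benzofuran-7-yl}lithium | [Li]c1c(OCOC)ccc2cc(-c3cc(CC=C(C)C)c(O[Si](C(C)C)(C(C)C)C(C)C)cc3O[Si](C(C)C)(C(C)C)C(C)C)oc12 | intermediate (not isolated)
16 | {6-(methoxymethoxy)-2-[5-prenyl-2,4-bis(triisopropylsilyloxy)phenyl]-1-benzofuran-7-yl}copper | [Cu]c1c(OCOC)ccc2cc(-c3cc(CC=C(C)C)c(O[Si](C(C)C)(C(C)C)C(C)C)cc3O[Si](C(C)C)(C(C)C)C(C)C)oc12 | intermediate (not isolated)
17 | 6-(methoxymethoxy)-7-prenyl-2-[5-prenyl-2,4-bis(triisopropylsilyloxy)phenyl]-1-benzofuran | COCOc1ccc2cc(-c3cc(CC=C(C)C)c(O[Si](C(C)C)(C(C)C)C(C)C)cc3O[Si](C(C)C)(C(C)C)C(C)C)oc2c1CC=C(C)C | intermediate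
18 | N,N-dimethyl iminium chloride of aldehyde 19 (C3–CH=NMe2+ Cl−) | C[N+](C)=Cc1c(-c2cc(CC=C(C)C)c(O[Si](C(C)C)(C(C)C)C(C)C)cc2O[Si](C(C)C)(C(C)C)C(C)C)oc2c(CC=C(C)C)c(OCOC)ccc12.[Cl-] | intermediate (not isolated)
19 | 6-(methoxymethoxy)-7-prenyl-2-[5-prenyl-2,4-bis(triisopropylsilyloxy)phenyl]-1-benzofuran-3-carbaldehyde | COCOc1ccc2c(C=O)c(-c3cc(CC=C(C)C)c(O[Si](C(C)C)(C(C)C)C(C)C)cc3O[Si](C(C)C)(C(C)C)C(C)C)oc2c1CC=C(C)C | intermediate
20 | 6-hydroxy-7-prenyl-2-[5-prenyl-2,4-bis(triisopropylsilyloxy)phenyl]-1-benzofuran-3-carbaldehyde | Oc1ccc2c(C=O)c(-c3cc(CC=C(C)C)c(O[Si](C(C)C)(C(C)C)C(C)C)cc3O[Si](C(C)C)(C(C)C)C(C)C)oc2c1CC=C(C)C | intermediate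
21 | Eryvarin Q, 2-(2,4-dihydroxy-5-prenylphenyl)-6-hydroxy-7-prenyl-1-benzofuran-3-carbaldehyde | CC(C)=CCc1cc(-c2oc3c(CC=C(C)C)c(O)ccc3c2C=O)c(O)cc1O | target

**Step count and risks**

Total steps: 9. Longest linear sequence: 7 (steps 3–9 from 4,6-dibromoresorcinol; equally steps 1, 2, 5–9 from the acid).

Steps most likely to fail:

1. Step 6. The amide base may metalate elsewhere (the benzylic/allylic CH2 groups, H-5), the aryne may be intercepted intermolecularly before the enolate oxygen closes the ring, or the C7 anion may be protonated before copper exchange. The fallback uses known chemistry, sets out from 9 and returns at 17. (2-Bromo-4-hydroxyphenyl)acetic acid is converted as in steps 1 and 2 into 2-(2-bromo-4-hydroxyphenyl)-N-methoxy-N-methylacetamide F1 and then its MOM ether, 2-[2-bromo-4-(methoxymethoxy)phenyl]-N-methoxy-N-methylacetamide F2. Grignard reagent 11, made from 9 as in step 5, should add to F2 to give the isomeric ketone 2-[2-bromo-4-(methoxymethoxy)phenyl]-1-[5-prenyl-2,4-bis(triisopropylsilyloxy)phenyl]ethan-1-one F3, in which bromine sits on the carbon that becomes C7a. Palladium-catalysed intramolecular O-arylation of its enolate (Pd2(dba)3, DPEphos, Cs2CO3, toluene, 100 °C) should give the 7-unsubstituted benzofuran, 6-(methoxymethoxy)-2-[5-prenyl-2,4-bis(triisopropylsilyloxy)phenyl]-1-benzofuran F4. Directed ortho-lithiation between O1 and the MOM ether (n-BuLi, THF, −78 → −20 °C), CuBr·SMe2 and prenyl bromide 6 should then deliver 17.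

2. Step 7. The acidic chloroiminium medium may strip the MOM group, add HCl to or attack the prenyl double bonds, or substitute C5 of the benzo ring instead of C3. The fallback sets out from 17 and returns at 19. Neutral iodination with N-iodosuccinimide (MeCN/CH2Cl2, 0 °C) should give 3-iodo-6-(methoxymethoxy)-7-prenyl-2-[5-prenyl-2,4-bis(triisopropylsilyloxy)phenyl]-1-benzofuran F5. Iodine–magnesium exchange (i-PrMgCl·LiCl, THF, −20 °C) and quenching with DMF should then give aldehyde 19.

3. Step 5. The hindered aryl nucleophile may deprotonate the acidic benzylic CH2 of the amide instead of adding, which would return the debrominated arene. The fallback sets out from 3 (with 9 as the source of aryllithium 10) and returns at 12. DIBAL-H (THF, −78 °C) should reduce 3 to 2-[3-bromo-4-(methoxymethoxy)phenyl]acetaldehyde F6. Aryllithium 10 is added at −78 °C, where carbonyl addition to an aldehyde is much faster than proton transfer, to give racemic 2-[3-bromo-4-(methoxymethoxy)phenyl]-1-[5-prenyl-2,4-bis(triisopropylsilyloxy)phenyl]ethan-1-ol F7. Dess–Martin oxidation should then give ketone 12.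

**Further compounds**

F1 | step 6 | 2-(2-bromo-4-hydroxyphenyl)-N-methoxy-N-methylacetamide | CON(C)C(=O)Cc1ccc(O)cc1Br
F2 | step 6 | 2-[2-bromo-4-(methoxymethoxy)phenyl]-N-methoxy-N-methylacetamide | CON(C)C(=O)Cc1ccc(OCOC)cc1Br
F3 | step 6 | 2-[2-bromo-4-(methoxymethoxy)phenyl]-1-[5-prenyl-2,4-bis(triisopropylsilyloxy)phenyl]ethan-1-one | COCOc1ccc(CC(=O)c2cc(CC=C(C)C)c(O[Si](C(C)C)(C(C)C)C(C)C)cc2O[Si](C(C)C)(C(C)C)C(C)C)c(Br)c1
F4 | step 6 | 6-(methoxymethoxy)-2-[5-prenyl-2,4-bis(triisopropylsilyloxy)phenyl]-1-benzofuran | COCOc1ccc2cc(-c3cc(CC=C(C)C)c(O[Si](C(C)C)(C(C)C)C(C)C)cc3O[Si](C(C)C)(C(C)C)C(C)C)oc2c1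
F5 | step 7 | 3-iodo-6-(methoxymethoxy)-7-prenyl-2-[5-prenyl-2,4-bis(triisopropylsilyloxy)phenyl]-1-benzofuran | COCOc1ccc2c(I)c(-c3cc(CC=C(C)C)c(O[Si](C(C)C)(C(C)C)C(C)C)cc3O[Si](C(C)C)(C(C)C)C(C)C)oc2c1CC=C(C)C
F6 | step 5 | 2-[3-bromo-4-(methoxymethoxy)phenyl]acetaldehyde | COCOc1ccc(CC=O)cc1Br
F7 | step 5 | 2-[3-bromo-4-(methoxymethoxy)phenyl]-1-[5-prenyl-2,4-bis(triisopropylsilyloxy)phenyl]ethan-1-ol (racemic) | COCOc1ccc(CC(O)c2cc(CC=C(C)C)c(O[Si](C(C)C)(C(C)C)C(C)C)cc2O[Si](C(C)C)(C(C)C)C(C)C)cc1Br
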